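**Strategy.** The 1,2-dioxane is cut at the O1–C6 bond (ring numbered O1, O2, C3 carrying methyl and 8-phenyloctyl, C4, C5, C6 carrying methyl and the propanoic arm). The feature used is that quaternary C6 can be the methyl-bearing inner terminus of an (E)-trisubstituted allylic alcohol: a divalent-palladium SN2′ cyclisation lets the tertiary C3 hydroperoxide add to that carbon, closes the ring, expels the allylic hydroxyl and relays the carbinol configuration to C6 in one operation. The precursor is an acyclic (S)-allylic alcohol with a remote (S)-tertiary hydroperoxide. The propenyl group left on C6 supplies only the first arm carbon; ozonolysis and a two-carbon Wittig extension complete the arm.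

Key step: step 17

Assumption: the palladium cyclisation is taken to follow the syn-SN2′ course (peroxide oxygen enters on the face of the leaving hydroxyl); if it proved anti, the enantiomeric oxazaborolidine in step 4 would supply the (R)-carbinol and the same C6 configuration.

Step 1
Reactants: 1 hexane-2,5-dione; 2 tert-butyl (diethoxyphosphoryl)acetate
Product: 3 tert-butyl (2E)-3-methyl-6-oxohept-2-enoate
Conditions: NaH, THF, 0 °C to rt, 1 in fourfold excess
Reagents that add atoms: none
Why: Horner–Wadsworth–Emmons olefination of one of the two equivalent methyl ketones with the stabilised phosphonate anion should favour the (E)-enoate, the excess of the water-soluble diketone holds back double olefination, and the minor (Z)-isomer is to be removed by chromatography.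

Step 2
Reactants: 3 tert-butyl (2E)-3-methyl-6-oxohept-2-enoate; 4 diethyl {2-[methoxy(methyl)amino]-2-oxoethyl}phosphonate
Product: 5 tert-butyl (2E,6E)-8-[methoxy(methyl)amino]-3,6-dimethyl-8-oxoocta-2,6-dienoate
Conditions: NaH, THF, 0 °C to reflux
Reagents that add atoms: none
Why: A second Horner–Wadsworth–Emmons olefination at the remaining methyl ketone should give the (E)-configured N-methoxy-N-methyl enamide, so that the two chain ends differ from the outset and no statistical protection is needed; the (Z)-isomer is to be separated.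

Step 3
Reactants: 5 tert-butyl (2E,6E)-8-[methoxy(methyl)amino]-3,6-dimethyl-8-oxoocta-2,6-dienoate
Product: 6 tert-butyl (2E,6E)-3,6-dimethyl-8-oxonona-2,6-dienoate
Conditions: MeMgBr, THF, −20 to 0 °C
Reagents that add atoms: methylmagnesium bromide, C[Mg]Br
Why: Weinreb ketone synthesis, in which the chelated tetrahedral adduct stops the addition at the methyl ketone, the hindered tert-butyl enoate is not attacked at this temperature, and the β,β-disubstitution suppresses conjugate addition.

Step 4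
Reactants: 6 tert-butyl (2E,6E)-3,6-dimethyl-8-oxonona-2,6-dienoate
Product: 7 tert-butyl (2E,6E,8S)-8-hydroxy-3,6-dimethylnona-2,6-dienoate
Conditions: (R)-1-methyl-3,3-diphenyltetrahydro-1H,3H-pyrrolo[1,2-c][1,3,2]oxazaborole (20 mol %), catecholborane, toluene, −78 °C
Reagents that add atoms: none
Why: Corey–Bakshi–Shibata reduction, in which the alkenyl group acts as the large and the methyl as the small ketone substituent, so the (R)-oxazaborolidine should deliver hydride to the face that gives the (S)-carbinol, while the enoate is inert to catecholborane in the cold.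

Step 5
Reactants: 7 tert-butyl (2E,6E,8S)-8-hydroxy-3,6-dimethylnona-2,6-dienoate
Product: 8 tert-butyl (2E,6E,8S)-8-[(tert-butyldiphenylsilyl)oxy]-3,6-dimethylnona-2,6-dienoate
Conditions: tBuPh2SiCl, imidazole, DMF, rt
Reagents that add atoms: tert-butyl(chloro)diphenylsilane, CC(C)(C)[Si](Cl)(c1ccccc1)c1ccccc1
Why: Silylation of the secondary allylic alcohol gives an ether that should withstand hydride, the titanium epoxidation and the acidic peroxide step, and that keeps the carbinol from ionising or directing a second epoxidation.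

Step 6
Reactants: 8 tert-butyl (2E,6E,8S)-8-[(tert-butyldiphenylsilyl)oxy]-3,6-dimethylnona-2,6-dienoate
Product: 9 (2E,6E,8S)-8-[(tert-butyldiphenylsilyl)oxy]-3,6-dimethylnona-2,6-dien-1-ol
Conditions: iBu2AlH, CH2Cl2, −78 to 0 °C
Reagents that add atoms: none
Why: 1,2-Reduction of the enoate by the aluminium hydride should give the primary (E)-allylic alcohol without touching the alkenes or the silyl ether.

Step 7
Reactants: 9 (2E,6E,8S)-8-[(tert-butyldiphenylsilyl)oxy]-3,6-dimethylnona-2,6-dien-1-ol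
Product: 10 [(2S,3S)-3-{(3E,5S)-5-[(tert-butyldiphenylsilyl)oxy]-3-methylhex-3-en-1-yl}-3-methyloxiran-2-yl]methanol
Conditions: Ti(OiPr)4 (10 mol %), L-(+)-diethyl tartrate (12 mol %), tBuOOH, 4 Å molecular sieves, CH2Cl2, −20 °C
Reagents that add atoms: tert-butyl hydroperoxide, CC(C)(C)OO
Why: Sharpless asymmetric epoxidation, in which the titanium tartrate binds only the free primary allylic alcohol and with L-(+)-tartrate should deliver oxygen to the face that gives the (2S,3S)-oxirane, as for other (E)-3-methylalk-2-en-1-ols (reagent control sets both oxirane centres and the silylated alkene is not a substrate).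

Step 8
Reactants: 10 [(2S,3S)-3-{(3E,5S)-5-[(tert-butyldiphenylsilyl)oxy]-3-methylhex-3-en-1-yl}-3-methyloxiran-2-yl]methanol
Product: 11 (2S,3S)-2-{[(tert-butyldiphenylsilyl)oxy]methyl}-3-{(3E,5S)-5-[(tert-butyldiphenylsilyl)oxy]-3-methylhex-3-en-1-yl}-3-methyloxirane
Conditions: tBuPh2SiCl, imidazole, CH2Cl2, 0 °C to rt
Reagents that add atoms: tert-butyl(chloro)diphenylsilane, CC(C)(C)[Si](Cl)(c1ccccc1)c1ccccc1
Why: Silylation of the primary hydroxyl under neutral conditions (no Payne rearrangement) leaves only one hydroxyl beside the coming hydroperoxide, so that the later peroxyketal protection cannot be diverted into an acetonide of a free 1,2-diol.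

Step 9
Reactants: 11 (2S,3S)-2-{[(tert-butyldiphenylsilyl)oxy]methyl}-3-{(3E,5S)-5-[(tert-butyldiphenylsilyl)oxy]-3-methylhex-3-en-1-yl}-3-methyloxirane
Product: 12 (2S,3R,6E,8S)-1,8-bis[(tert-butyldiphenylsilyl)oxy]-3-hydroperoxy-3,6-dimethylnon-6-en-2-ol
Conditions: H2O2 (anhydrous, in Et2O, excess), H3PMo12O40 (3 mol %), Et2O, 0 °C to rt
Reagents that add atoms: hydrogen peroxide, OO
Why: Acid-catalysed perhydrolysis of a trisubstituted epoxide, in which H2O2 should open the activated oxirane at its tertiary carbon from the side opposite the breaking C–O bond (borderline SN2, inversion), which sets the hydroperoxide-bearing centre (the later ring C3) while the secondary carbinol keeps its configuration.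

Step 10
Reactants: 12 (2S,3R,6E,8S)-1,8-bis[(tert-butyldiphenylsilyl)oxy]-3-hydroperoxy-3,6-dimethylnon-6-en-2-ol
Product: 13 (2S,3R,6E,8S)-1,8-bis[(tert-butyldiphenylsilyl)oxy]-3-[(2-methoxypropan-2-yl)peroxy]-3,6-dimethylnon-6-en-2-ol
Conditions: 2-methoxypropene (1.5 equiv), pyridinium p-toluenesulfonate (5 mol %), CH2Cl2, 0 °C
Reagents that add atoms: 2-methoxypropene, COC(C)=C
Why: Acid-catalysed addition of the hydroperoxide to the enol ether gives the peroxyketal, and the unhindered OOH should react in preference to the secondary hydroxyl wedged between a quaternary carbon and the silyloxymethyl group, the cold weak acid not being expected to close a trioxane.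

Step 11
Reactants: 13 (2S,3R,6E,8S)-1,8-bis[(tert-butyldiphenylsilyl)oxy]-3-[(2-methoxypropan-2-yl)peroxy]-3,6-dimethylnon-6-en-2-ol
Product: 14 (2S,3R,6E,8S)-3-[(2-methoxypropan-2-yl)peroxy]-3,6-dimethylnon-6-ene-1,2,8-triol
Conditions: Bu4NF, AcOH, THF, 0 °C to rt
Reagents that add atoms: none
Why: Fluoride-mediated desilylation should remove both silyl ethers, and the acetate-buffered medium is neither acidic enough to hydrolyse the peroxyketal nor basic enough to harm the peroxide.

Step 12
Reactants: 14 (2S,3R,6E,8S)-3-[(2-methoxypropan-2-yl)peroxy]-3,6-dimethylnon-6-ene-1,2,8-triol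
Product: 15 (2R,5E,7S)-7-hydroxy-2-[(2-methoxypropan-2-yl)peroxy]-2,5-dimethyloct-5-enal
Conditions: NaIO4, NaHCO3, THF/H2O, 0 °C
Reagents that add atoms: none
Why: Periodate glycol cleavage acts only on the 1,2-diol and should give the α-peroxy aldehyde, which has no α-hydrogen and so can neither epimerise nor fragment by base-induced loss of the peroxide.

Step 13
Reactants: 16 (7-bromoheptyl)benzene
Product: 17 triphenyl(7-phenylheptyl)phosphonium bromide
Conditions: PPh3, MeCN, reflux
Reagents that add atoms: triphenylphosphine, c1ccc(cc1)P(c1ccccc1)c1ccccc1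
Why: SN2 quaternisation of triphenylphosphine by the primary bromide gives the phosphonium salt.

Step 14
Reactants: 15 (2R,5E,7S)-7-hydroxy-2-[(2-methoxypropan-2-yl)peroxy]-2,5-dimethyloct-5-enal; 17 triphenyl(7-phenylheptyl)phosphonium bromide
Product: 18 (2S,3E,7R,8Z)-7-[(2-methoxypropan-2-yl)peroxy]-4,7-dimethyl-15-phenylpentadeca-3,8-dien-2-ol
Conditions: 17 (2 equiv), NaN(SiMe3)2 (1.9 equiv), THF, −78 °C, then 15, to 0 °C
Reagents that add atoms: none
Why: Wittig olefination with the non-stabilised ylide should give mainly the (Z)-alkene (its geometry is irrelevant, as it is reduced next), and peroxyketals and free hydroxyls are known to tolerate such ylides at low temperature.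

Step 15
Reactants: 18 (2S,3E,7R,8Z)-7-[(2-methoxypropan-2-yl)peroxy]-4,7-dimethyl-15-phenylpentadeca-3,8-dien-2-ol
Product: 19 (2S,3E,7S)-7-[(2-methoxypropan-2-yl)peroxy]-4,7-dimethyl-15-phenylpentadec-3-en-2-ol
Conditions: 2-nitrobenzenesulfonohydrazide, Et3N, CH2Cl2, rt
Reagents that add atoms: none
Why: Diimide reduction transfers H2 in a concerted way that is much faster for the 1,2-disubstituted alkene than for the trisubstituted one and leaves the O–O bond intact, which metal-catalysed hydrogenation would not.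

Step 16
Reactants: 19 (2S,3E,7S)-7-[(2-methoxypropan-2-yl)peroxy]-4,7-dimethyl-15-phenylpentadec-3-en-2-ol
Product: 20 (2S,3E,7S)-7-hydroperoxy-4,7-dimethyl-15-phenylpentadec-3-en-2-ol
Conditions: AcOH/THF/H2O (4:2:1), rt
Reagents that add atoms: none
Why: Mild acid hydrolysis of the peroxyketal cleaves only the ketal C–O bonds, so the tertiary hydroperoxide is freed with its configuration unchanged and the allylic alcohol should survive.

Step 17
Reactants: 20 (2S,3E,7S)-7-hydroperoxy-4,7-dimethyl-15-phenylpentadec-3-en-2-ol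
Product: 21 (3S,6R)-3,6-dimethyl-3-(8-phenyloctyl)-6-[(1E)-prop-1-en-1-yl]-1,2-dioxane
Conditions: PdCl2(MeCN)2 (10 mol %), THF, 0 °C, high dilution
Reagents that add atoms: none
Why: Proposed new method: PdCl2(MeCN)2 should bind the C3=C4 alkene of 20 on the face of the C2 hydroxyl in the conformer that keeps the carbinol hydrogen in the alkene plane beside the C4 methyl (allylic 1,3-strain); the terminal hydroperoxide oxygen then adds to C4 on that face and syn loss of Pd(OH)Cl across C3–C2 gives water, the (E)-propenyl group and divalent palladium again, with no redox change. The closest known reaction types are the PdCl2(MeCN)2-catalysed stereospecific SN2′ cyclisation of hydroxy allylic alcohols to tetrahydropyrans and the cyclisation of unsaturated tertiary hydroperoxides to 1,2-dioxanes under divalent palladium; new here is a hydroperoxide nucleophile with 1,3-chirality transfer onto a fully substituted carbon. The 1,2-dioxane closes 6-exo-trig through the O1–C6 bond. The new C6 centre is controlled by the (S)-carbinol through the (E)-alkene geometry, which on the syn course maps onto (6R). The step needs the peroxide oxygen to attack C4 and not C3 (7-endo) and the O–O bond and carbinol to survive; the six-membered transition state, dilution, and the absence of phosphines and of zerovalent palladium should secure this.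

Step 18
Reactants: 21 (3S,6R)-3,6-dimethyl-3-(8-phenyloctyl)-6-[(1E)-prop-1-en-1-yl]-1,2-dioxane
Product: 23 (3R,6S)-3,6-dimethyl-6-(8-phenyloctyl)-1,2-dioxane-3-carbaldehyde, via ozonide 22 (not isolated)
Conditions: O3 (to the first trace of blue), CH2Cl2, −78 °C; then PPh3, −78 °C to rt
Reagents that add atoms: ozone, [O-][O+]=O
Why: Ozonolysis with reductive work-up cuts the only alkene (the arene is far slower at −78 °C and the hindered dialkyl peroxide is inert to PPh3 at rt) and should leave the aldehyde on quaternary C6, which cannot epimerise.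

Step 19
Reactants: 23 (3R,6S)-3,6-dimethyl-6-(8-phenyloctyl)-1,2-dioxane-3-carbaldehyde; 24 methyl (triphenylphosphoranylidene)acetate
Product: 25 methyl (2E)-3-[(3R,6S)-3,6-dimethyl-6-(8-phenyloctyl)-1,2-dioxan-3-yl]prop-2-enoate
Conditions: 24, CH2Cl2, rt
Reagents that add atoms: none
Why: Wittig olefination with the stabilised ylide runs under neutral conditions that α-peroxy aldehydes tolerate and should give the (E)-enoate, which adds the last two arm carbons.

Step 20
Reactants: 25 methyl (2E)-3-[(3R,6S)-3,6-dimethyl-6-(8-phenyloctyl)-1,2-dioxan-3-yl]prop-2-enoate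
Product: 26 methyl 3-[(3R,6S)-3,6-dimethyl-6-(8-phenyloctyl)-1,2-dioxan-3-yl]propanoate
Conditions: 2-nitrobenzenesulfonohydrazide (excess), Et3N, CH2Cl2, rt
Reagents that add atoms: none
Why: Diimide reduction should saturate the disubstituted enoate alkene without cleaving the O–O bond.

Step 21
Reactants: 26 methyl 3-[(3R,6S)-3,6-dimethyl-6-(8-phenyloctyl)-1,2-dioxan-3-yl]propanoate
Product: 27 3-[(3R,6S)-3,6-dimethyl-6-(8-phenyloctyl)-1,2-dioxan-3-yl]propanoic acid (CNP0390528.1)
Conditions: LiOH, THF/H2O, 0 °C to rt; 1 M HCl on work-up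
Reagents that add atoms: lithium hydroxide, [Li+].[OH-]
Why: Saponification of the methyl ester should proceed without harm to the peroxide, because both peroxide carbons are fully substituted and base-induced Kornblum–DeLaMare fragmentation is impossible.

**Compound list**

1 | hexane-2,5-dione | CC(=O)CCC(C)=O | starting material
2 | tert-butyl (diethoxyphosphoryl)acetate | CCOP(=O)(CC(=O)OC(C)(C)C)OCC | starting material
3 | tert-butyl (2E)-3-methyl-6-oxohept-2-enoate | CC(C)(C)OC(=O)/C=C(\C)CCC(C)=O | intermediate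
4 | diethyl {2-[methoxy(methyl)amino]-2-oxoethyl}phosphonate | CCOP(=O)(CC(=O)N(C)OC)OCC | starting material
5 | tert-butyl (2E,6E)-8-[methoxy(methyl)amino]-3,6-dimethyl-8-oxoocta-2,6-dienoate | CC(C)(C)OC(=O)/C=C(\C)CC/C(C)=C/C(=O)N(C)OC | intermediate
6 | tert-butyl (2E,6E)-3,6-dimethyl-8-oxonona-2,6-dienoate | CC(C)(C)OC(=O)/C=C(\C)CC/C(C)=C/C(C)=O | intermediate
7 | tert-butyl (2E,6E,8S)-8-hydroxy-3,6-dimethylnona-2,6-dienoate | CC(C)(C)OC(=O)/C=C(\C)CC/C(C)=C/[C@H](C)O | intermediate
8 | tert-butyl (2E,6E,8S)-8-[(tert-butyldiphenylsilyl)oxy]-3,6-dimethylnona-2,6-dienoate | CC(C)(C)OC(=O)/C=C(\C)CC/C(C)=C/[C@H](C)O[Si](c1ccccc1)(c1ccccc1)C(C)(C)C | intermediate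
9 | (2E,6E,8S)-8-[(tert-butyldiphenylsilyl)oxy]-3,6-dimethylnona-2,6-dien-1-ol | OC/C=C(\C)CC/C(C)=C/[C@H](C)O[Si](c1ccccc1)(c1ccccc1)C(C)(C)C | intermediate
10 | [(2S,3S)-3-{(3E,5S)-5-[(tert-butyldiphenylsilyl)oxy]-3-methylhex-3-en-1-yl}-3-methyloxiran-2-yl]methanol | OC[C@@H]1O[C@@]1(C)CC/C(C)=C/[C@H](C)O[Si](c1ccccc1)(c1ccccc1)C(C)(C)C | intermediate
11 | (2S,3S)-2-{[(tert-butyldiphenylsilyl)oxy]methyl}-3-{(3E,5S)-5-[(tert-butyldiphenylsilyl)oxy]-3-methylhex-3-en-1-yl}-3-methyloxirane | CC(C)(C)[Si](c1ccccc1)(c1ccccc1)OC[C@@H]1O[C@@]1(C)CC/C(C)=C/[C@H](C)O[Si](c1ccccc1)(c1ccccc1)C(C)(C)C | intermediate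
12 | (2S,3R,6E,8S)-1,8-bis[(tert-butyldiphenylsilyl)oxy]-3-hydroperoxy-3,6-dimethylnon-6-en-2-ol | C[C@](OO)([C@@H](O)CO[Si](c1ccccc1)(c1ccccc1)C(C)(C)C)CC/C(C)=C/[C@H](C)O[Si](c1ccccc1)(c1ccccc1)C(C)(C)C | intermediate
13 | (2S,3R,6E,8S)-1,8-bis[(tert-butyldiphenylsilyl)oxy]-3-[(2-methoxypropan-2-yl)peroxy]-3,6-dimethylnon-6-en-2-ol | C[C@](OOC(C)(C)OC)([C@@H](O)CO[Si](c1ccccc1)(c1ccccc1)C(C)(C)C)CC/C(C)=C/[C@H](C)O[Si](c1ccccc1)(c1ccccc1)C(C)(C)C | intermediate
14 | (2S,3R,6E,8S)-3-[(2-methoxypropan-2-yl)peroxy]-3,6-dimethylnon-6-ene-1,2,8-triol | C[C@](OOC(C)(C)OC)([C@@H](O)CO)CC/C(C)=C/[C@H](C)O | intermediate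
15 | (2R,5E,7S)-7-hydroxy-2-[(2-methoxypropan-2-yl)peroxy]-2,5-dimethyloct-5-enal | C[C@](OOC(C)(C)OC)(C=O)CC/C(C)=C/[C@H](C)O | intermediate
16 | (7-bromoheptyl)benzene | BrCCCCCCCc1ccccc1 | starting material
17 | triphenyl(7-phenylheptyl)phosphonium bromide | [Br-].c1ccc(cc1)CCCCCCC[P+](c1ccccc1)(c1ccccc1)c1ccccc1 | intermediate
18 | (2S,3E,7R,8Z)-7-[(2-methoxypropan-2-yl)peroxy]-4,7-dimethyl-15-phenylpentadeca-3,8-dien-2-ol | C[C@](OOC(C)(C)OC)(/C=C\CCCCCCc1ccccc1)CC/C(C)=C/[C@H](C)O | intermediate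
19 | (2S,3E,7S)-7-[(2-methoxypropan-2-yl)peroxy]-4,7-dimethyl-15-phenylpentadec-3-en-2-ol | C[C@](OOC(C)(C)OC)(CCCCCCCCc1ccccc1)CC/C(C)=C/[C@H](C)O | intermediate
20 | (2S,3E,7S)-7-hydroperoxy-4,7-dimethyl-15-phenylpentadec-3-en-2-ol | C[C@](OO)(CCCCCCCCc1ccccc1)CC/C(C)=C/[C@H](C)O | intermediate (key-step precursor)
21 | (3S,6R)-3,6-dimethyl-3-(8-phenyloctyl)-6-[(1E)-prop-1-en-1-yl]-1,2-dioxane | C[C@]1(CCCCCCCCc2ccccc2)CC[C@](C)(/C=C/C)OO1 | intermediate (key-step product)
22 | 3-[(3R,6S)-3,6-dimethyl-6-(8-phenyloctyl)-1,2-dioxan-3-yl]-5-methyl-1,2,4-trioxolane (ozonide, mixture at the trioxolane carbons) | C[C@]1(CCCCCCCCc2ccccc2)CC[C@](C)(C2OOC(C)O2)OO1 | intermediate (not isolated)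
23 | (3R,6S)-3,6-dimethyl-6-(8-phenyloctyl)-1,2-dioxane-3-carbaldehyde | C[C@]1(CCCCCCCCc2ccccc2)CC[C@](C)(C=O)OO1 | intermediate
24 | methyl (triphenylphosphoranylidene)acetate | COC(=O)C=P(c1ccccc1)(c1ccccc1)c1ccccc1 | starting material
25 | methyl (2E)-3-[(3R,6S)-3,6-dimethyl-6-(8-phenyloctyl)-1,2-dioxan-3-yl]prop-2-enoate | C[C@]1(CCCCCCCCc2ccccc2)CC[C@](C)(/C=C/C(=O)OC)OO1 | intermediate
26 | methyl 3-[(3R,6S)-3,6-dimethyl-6-(8-phenyloctyl)-1,2-dioxan-3-yl]propanoate | C[C@]1(CCCCCCCCc2ccccc2)CC[C@](C)(CCC(=O)OC)OO1 | intermediate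
27 | 3-[(3R,6S)-3,6-dimethyl-6-(8-phenyloctyl)-1,2-dioxan-3-yl]propanoic acid | C[C@]1(CCCCCCCCc2ccccc2)CC[C@](C)(CCC(=O)O)OO1 | target

**Step count.** Total: 21 steps. Longest linear sequence: 20 steps (steps 1–12 and 14–21); step 13 is a one-step side branch.

**Steps most likely to fail**

Step 17 (proposed new method). The hydroperoxide may be decomposed by the palladium salt, the carbinol may be oxidised, or the oxypalladation may lose facial fidelity so that C6 forms as a mixture. The fallback uses known chemistry, sets out from 19 and comes back at 23. Sharpless epoxidation of the secondary allylic alcohol of 19 (Ti(OiPr)4, L-(+)-diisopropyl tartrate, tBuOOH; the (S)-carbinol is the matched case and should give the anti epoxy alcohol) would give (1S)-1-[(2S,3S)-3-{(3S)-3-[(2-methoxypropan-2-yl)peroxy]-3-methyl-11-phenylundecyl}-3-methyloxiran-2-yl]ethan-1-ol F1. Aqueous acetic acid would free the hydroperoxide to give (1S)-1-{(2S,3S)-3-[(3S)-3-hydroperoxy-3-methyl-11-phenylundecyl]-3-methyloxiran-2-yl}ethan-1-ol F2. Under camphorsulfonic acid in CH2Cl2 the hydroperoxide should open the oxirane at its tertiary carbon (6-exo, inversion, the established acid-mediated hydroperoxide–epoxide cyclisation) to give (1S,2S)-1-[(3R,6S)-3,6-dimethyl-6-(8-phenyloctyl)-1,2-dioxan-3-yl]propane-1,2-diol F3. Cleavage of this diol with NaIO4 gives aldehyde 23, so steps 16 to 18 are bypassed.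

Step 9. The tertiary carbon may partly ionise during the opening, which would erode the configuration of the future ring C3, or the peroxomolybdate may oxidise the trisubstituted alkene. The fallback sets out from 10 and comes back at 19; it replaces the epoxide by an oxetane, whose perhydrolysis at a tertiary carbon is known to be stereospecific.
- NaAlH2(OCH2CH2OCH3)2 should open 10 at C2 to give (3S,6E,8S)-8-[(tert-butyldiphenylsilyl)oxy]-3,6-dimethylnon-6-ene-1,3-diol F4.
- Tosylation of the primary hydroxyl would give (3S,6E,8S)-8-[(tert-butyldiphenylsilyl)oxy]-3-hydroxy-3,6-dimethylnon-6-en-1-yl 4-methylbenzenesulfonate F5, and KOtBu would close (2S)-2-{(3E,5S)-5-[(tert-butyldiphenylsilyl)oxy]-3-methylhex-3-en-1-yl}-2-methyloxetane F6.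
- Ethereal H2O2 with catalytic Me3SiOSO2CF3 should open the oxetane at the tertiary carbon with inversion to give (3R,6E,8S)-8-[(tert-butyldiphenylsilyl)oxy]-3-hydroperoxy-3,6-dimethylnon-6-en-1-ol F7.
- 2-Methoxypropene with pyridinium p-toluenesulfonate would cap the hydroperoxide as (3R,6E,8S)-8-[(tert-butyldiphenylsilyl)oxy]-3-[(2-methoxypropan-2-yl)peroxy]-3,6-dimethylnon-6-en-1-ol F8 (a mixed ketal on the primary hydroxyl would be removed by brief methanolysis).
- Dess–Martin oxidation would give (3R,6E,8S)-8-[(tert-butyldiphenylsilyl)oxy]-3-[(2-methoxypropan-2-yl)peroxy]-3,6-dimethylnon-6-enal F9.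
- Wittig reaction with the ylide from triphenyl(6-phenylhexyl)phosphonium bromide F10 (made from (6-bromohexyl)benzene and PPh3) would give tert-butyl{[(2S,3E,7R,9Z)-7-[(2-methoxypropan-2-yl)peroxy]-4,7-dimethyl-15-phenylpentadeca-3,9-dien-2-yl]oxy}diphenylsilane F11.
- Diimide would reduce this to tert-butyl{[(2S,3E,7S)-7-[(2-methoxypropan-2-yl)peroxy]-4,7-dimethyl-15-phenylpentadec-3-en-2-yl]oxy}diphenylsilane F12, and Bu4NF would then give 19.

Step 14. The non-stabilised ylide may add only slowly to the neopentyl-type α-peroxy aldehyde, so that attack on the O–O bond or fragmentation of the aldehyde competes. The fallback sets out from 15 and comes back at 19; it moves the non-stabilised Wittig reaction to an unhindered enal, a sequence known for α-peroxy aldehydes. The stabilised, neutral ylide (triphenylphosphoranylidene)acetaldehyde would convert 15 into (2E,4R,7E,9S)-9-hydroxy-4-[(2-methoxypropan-2-yl)peroxy]-4,7-dimethyldeca-2,7-dienal F13. The ylide from triphenyl(5-phenylpentyl)phosphonium bromide F14 (made from (5-bromopentyl)benzene and PPh3) would then give (2S,3E,7R,8E,10Z)-7-[(2-methoxypropan-2-yl)peroxy]-4,7-dimethyl-15-phenylpentadeca-3,8,10-trien-2-ol F15. Diimide should saturate both disubstituted alkenes of F15 and spare the trisubstituted one, which gives 19.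

**Further compounds**

F1 | step 17 | (1S)-1-[(2S,3S)-3-{(3S)-3-[(2-methoxypropan-2-yl)peroxy]-3-methyl-11-phenylundecyl}-3-methyloxiran-2-yl]ethan-1-ol | C[C@](OOC(C)(C)OC)(CCCCCCCCc1ccccc1)CC[C@]1(C)O[C@H]1[C@H](C)O
F2 | step 17 | (1S)-1-{(2S,3S)-3-[(3S)-3-hydroperoxy-3-methyl-11-phenylundecyl]-3-methyloxiran-2-yl}ethan-1-ol | C[C@](OO)(CCCCCCCCc1ccccc1)CC[C@]1(C)O[C@H]1[C@H](C)O
F3 | step 17 | (1S,2S)-1-[(3R,6S)-3,6-dimethyl-6-(8-phenyloctyl)-1,2-dioxan-3-yl]propane-1,2-diol | C[C@]1(CCCCCCCCc2ccccc2)CC[C@](C)([C@@H](O)[C@H](C)O)OO1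
F4 | step 9 | (3S,6E,8S)-8-[(tert-butyldiphenylsilyl)oxy]-3,6-dimethylnon-6-ene-1,3-diol | C[C@@](O)(CCO)CC/C(C)=C/[C@H](C)O[Si](c1ccccc1)(c1ccccc1)C(C)(C)C
F5 | step 9 | (3S,6E,8S)-8-[(tert-butyldiphenylsilyl)oxy]-3-hydroxy-3,6-dimethylnon-6-en-1-yl 4-methylbenzenesulfonate | C[C@@](O)(CCOS(=O)(=O)c1ccc(C)cc1)CC/C(C)=C/[C@H](C)O[Si](c1ccccc1)(c1ccccc1)C(C)(C)C
F6 | step 9 | (2S)-2-{(3E,5S)-5-[(tert-butyldiphenylsilyl)oxy]-3-methylhex-3-en-1-yl}-2-methyloxetane | C[C@@]1(CCO1)CC/C(C)=C/[C@H](C)O[Si](c1ccccc1)(c1ccccc1)C(C)(C)C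
F7 | step 9 | (3R,6E,8S)-8-[(tert-butyldiphenylsilyl)oxy]-3-hydroperoxy-3,6-dimethylnon-6-en-1-ol | C[C@](OO)(CCO)CC/C(C)=C/[C@H](C)O[Si](c1ccccc1)(c1ccccc1)C(C)(C)C
F8 | step 9 | (3R,6E,8S)-8-[(tert-butyldiphenylsilyl)oxy]-3-[(2-methoxypropan-2-yl)peroxy]-3,6-dimethylnon-6-en-1-ol | C[C@](OOC(C)(C)OC)(CCO)CC/C(C)=C/[C@H](C)O[Si](c1ccccc1)(c1ccccc1)C(C)(C)C
F9 | step 9 | (3R,6E,8S)-8-[(tert-butyldiphenylsilyl)oxy]-3-[(2-methoxypropan-2-yl)peroxy]-3,6-dimethylnon-6-enal | C[C@](OOC(C)(C)OC)(CC=O)CC/C(C)=C/[C@H](C)O[Si](c1ccccc1)(c1ccccc1)C(C)(C)C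
F10 | step 9 | triphenyl(6-phenylhexyl)phosphonium bromide | [Br-].c1ccc(cc1)CCCCCC[P+](c1ccccc1)(c1ccccc1)c1ccccc1
F11 | step 9 | tert-butyl{[(2S,3E,7R,9Z)-7-[(2-methoxypropan-2-yl)peroxy]-4,7-dimethyl-15-phenylpentadeca-3,9-dien-2-yl]oxy}diphenylsilane | C[C@](OOC(C)(C)OC)(C/C=C\CCCCCc1ccccc1)CC/C(C)=C/[C@H](C)O[Si](c1ccccc1)(c1ccccc1)C(C)(C)C
F12 | step 9 | tert-butyl{[(2S,3E,7S)-7-[(2-methoxypropan-2-yl)peroxy]-4,7-dimethyl-15-phenylpentadec-3-en-2-yl]oxy}diphenylsilane | C[C@](OOC(C)(C)OC)(CCCCCCCCc1ccccc1)CC/C(C)=C/[C@H](C)O[Si](c1ccccc1)(c1ccccc1)C(C)(C)C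
F13 | step 14 | (2E,4R,7E,9S)-9-hydroxy-4-[(2-methoxypropan-2-yl)peroxy]-4,7-dimethyldeca-2,7-dienal | C[C@](OOC(C)(C)OC)(/C=C/C=O)CC/C(C)=C/[C@H](C)O
F14 | step 14 | triphenyl(5-phenylpentyl)phosphonium bromide | [Br-].c1ccc(cc1)CCCCC[P+](c1ccccc1)(c1ccccc1)c1ccccc1
F15 | step 14 | (2S,3E,7R,8E,10Z)-7-[(2-methoxypropan-2-yl)peroxy]-4,7-dimethyl-15-phenylpentadeca-3,8,10-trien-2-ol | C[C@](OOC(C)(C)OC)(/C=C/C=C\CCCCc1ccccc1)CC/C(C)=C/[C@H](C)O
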